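**Plan**

1. Units: 1 = the 4-hydroxyphenyl (epiafzelechin) flavan, 2 = the epicatechin unit on C6 of unit 1, 3 = the epicatechin unit on C4 of unit 1, 4 = the terminal epicatechin unit on C4 of unit 3.
2. Retrosynthesis: after removal of eighteen benzyl ethers and one acetate, cut C4–C4a of unit 3 (ring C), then C4(unit 3)–C6(unit 4), then O1–C2 of unit 3, then C4(unit 2)–C6(unit 1) and C4(unit 1)–C8(unit 3).
3. Enabling feature: ring A of unit 3 carries unit 1 on C8, so the ether oxygen O1 is flanked by only one unsubstituted ortho carbon, C4a, and C4 has to bear C6 of unit 4 trans to O3, which is what an acetate-bridged C4 cation delivers.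
4. Forward: the ring A aryl of unit 3 adds to the C4 ketone of unit 1, then C6-lithiated unit 1 adds to the C4 ketone of unit 2 (each followed by ionic hydrogenation); the freed phenol opens a cis-glycidate; C6-lithiated unit 4 adds to the derived aldehyde; ring C of unit 3 closes last.
5. Stereochemistry: C2/C3 of units 1, 2 and 4 come from (−)-epiafzelechin and (−)-epicatechin; the 4α (all-cis) bonds of units 1 and 2 come from β-face hydride delivery; in unit 3, C3 comes from a Jacobsen epoxidation, C2 from SN2 inversion and C4 from the acetoxonium-controlled ring closure.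

Key step: step 27

Remark: (−)-epiafzelechin is taken as the purchasable source of unit 1 because its 2,3-cis array is already in place (a 2,3-trans dihydroflavonol would need C3 inversion); α denotes the face of the 2-aryl group of each flavan, β the opposite face.

**Route**

Step 1
Reactants: 1 (−)-epicatechin
Product: 3 3,5,7,3',4'-penta-O-benzyl-(−)-epicatechin, via tetra-O-benzylepicatechin 2 (not isolated)
Conditions: BnBr, K2CO3, DMF, 0 °C to rt; then NaH, n-Bu4NI (cat.), 0 °C to rt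
Reagents that add atoms: benzyl bromide, BrCc1ccccc1
Why: Williamson etherification, in which carbonate benzylates the four phenols and the alkoxide formed with NaH then benzylates the secondary 3-OH, leaving C2 and C3 untouched.

Step 2
Reactants: 3 3,5,7,3',4'-penta-O-benzyl-(−)-epicatechin
Product: 4 3,5,7,3',4'-penta-O-benzyl-4β-hydroxyepicatechin
Conditions: DDQ, CH2Cl2/H2O (18:1), rt
Reagents that add atoms: water, O
Why: DDQ benzylic oxidation by hydride abstraction gives the ring A-stabilised C4 cation, which water should trap anti to the 3-benzyloxy group (4β-OH), a centre that is removed in step 3.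

Step 3
Reactants: 4 3,5,7,3',4'-penta-O-benzyl-4β-hydroxyepicatechin
Product: 5 3,5,7,3',4'-penta-O-benzyl-4-oxoepicatechin (2,3-cis flavan-4-one, unit 2 ketone)
Conditions: Dess–Martin periodinane, CH2Cl2, rt
Reagents that add atoms: none
Why: Dess–Martin oxidation of the benzylic alcohol under non-basic conditions, which should spare the epimerisable cis C3 centre.

Step 4
Reactants: 3 3,5,7,3',4'-penta-O-benzyl-(−)-epicatechin
Product: 6 8-iodo-3,5,7,3',4'-penta-O-benzylepicatechin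
Conditions: NIS, CH2Cl2, 0 °C to rt
Reagents that add atoms: N-iodosuccinimide, O=C1CCC(=O)N1I
Why: electrophilic aromatic iodination, which in 5,7-dialkoxyflavans goes to C8, the less hindered of the two activated ring A positions, as in the well-known C8 bromination.

Step 5
Reactants: 6 8-iodo-3,5,7,3',4'-penta-O-benzylepicatechin
Product: 7 6-bromo-8-iodo-3,5,7,3',4'-penta-O-benzylepicatechin
Conditions: NBS, CH2Cl2, −20 °C to rt
Reagents that add atoms: N-bromosuccinimide, O=C1CCC(=O)N1Br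
Why: electrophilic aromatic bromination at C6, the only free position left on the trioxygenated ring A.

Step 6
Reactants: 7 6-bromo-8-iodo-3,5,7,3',4'-penta-O-benzylepicatechin
Product: 9 6-bromo-3,5,7,3',4'-penta-O-benzylepicatechin, via C8 arylmagnesium chloride 8 (not isolated)
Conditions: i-PrMgCl·LiCl, THF, −20 to 0 °C; then MeOH
Reagents that add atoms: none
Why: iodine–magnesium exchange is far faster at the aryl iodide than at the aryl bromide, so protonation of the Grignard reagent should leave a halogen at C6 only.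

Step 7
Reactants: 10 (−)-epiafzelechin
Product: 12 3,5,7,4'-tetra-O-benzyl-(−)-epiafzelechin, via tri-O-benzylepiafzelechin 11 (not isolated)
Conditions: BnBr, K2CO3, DMF, 0 °C to rt; then NaH, n-Bu4NI (cat.), 0 °C to rt
Reagents that add atoms: benzyl bromide, BrCc1ccccc1
Why: the same two-stage Williamson etherification as in step 1, with phenols first and the 3-OH second.

Step 8
Reactants: 12 3,5,7,4'-tetra-O-benzyl-(−)-epiafzelechin
Product: 13 8-iodo-3,5,7,4'-tetra-O-benzylepiafzelechin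
Conditions: NIS, CH2Cl2, 0 °C to rt
Reagents that add atoms: N-iodosuccinimide, O=C1CCC(=O)N1I
Why: electrophilic aromatic iodination at C8 for the reason given in step 4.

Step 9
Reactants: 13 8-iodo-3,5,7,4'-tetra-O-benzylepiafzelechin
Product: 14 6-bromo-8-iodo-3,5,7,4'-tetra-O-benzylepiafzelechin
Conditions: NBS, CH2Cl2, −20 °C to rt
Reagents that add atoms: N-bromosuccinimide, O=C1CCC(=O)N1Br
Why: electrophilic aromatic bromination at the remaining ring A position C6.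

Step 10
Reactants: 14 6-bromo-8-iodo-3,5,7,4'-tetra-O-benzylepiafzelechin
Product: 16 6-bromo-3,5,7,4'-tetra-O-benzylepiafzelechin, via C8 arylmagnesium chloride 15 (not isolated)
Conditions: i-PrMgCl·LiCl, THF, −20 to 0 °C; then MeOH
Reagents that add atoms: none
Why: selective iodine–magnesium exchange and protonation as in step 6, which gives a robust C6 bromide that tolerates the acidic reduction of step 16.

Step 11
Reactants: 16 6-bromo-3,5,7,4'-tetra-O-benzylepiafzelechin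
Product: 17 6-bromo-3,5,7,4'-tetra-O-benzyl-4β-hydroxyepiafzelechin
Conditions: DDQ, CH2Cl2/H2O (18:1), rt
Reagents that add atoms: water, O
Why: DDQ benzylic oxidation at C4 with capture of the cation by water as in step 2, the new centre being removed in step 12.

Step 12
Reactants: 17 6-bromo-3,5,7,4'-tetra-O-benzyl-4β-hydroxyepiafzelechin
Product: 18 6-bromo-3,5,7,4'-tetra-O-benzyl-4-oxoepiafzelechin (2,3-cis flavan-4-one, unit 1 ketone)
Conditions: Dess–Martin periodinane, CH2Cl2, rt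
Reagents that add atoms: none
Why: Dess–Martin oxidation of the benzylic alcohol without base, as in step 3.

Step 13
Reactants: 19 3,5-bis(benzyloxy)phenol
Product: 20 2-bromo-3,5-bis(benzyloxy)phenol
Conditions: NBS, i-Pr2NH (10 mol %), CH2Cl2, −78 to 0 °C
Reagents that add atoms: N-bromosuccinimide, O=C1CCC(=O)N1Br
Why: amine-mediated ortho-selective bromination of a phenol, helped by the position between OH and OBn being less hindered than the one between the two benzyloxy groups.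

Step 14
Reactants: 20 2-bromo-3,5-bis(benzyloxy)phenol
Product: 21 1-allyloxy-2-bromo-3,5-bis(benzyloxy)benzene
Conditions: allyl bromide, K2CO3, acetone, reflux
Reagents that add atoms: allyl bromide, C=CCBr
Why: Williamson etherification, which masks the future O1 of unit 3 with a group that survives organolithiums and acid and is removable beside benzyl ethers.

Step 15
Reactants: 21 1-allyloxy-2-bromo-3,5-bis(benzyloxy)benzene; 18 6-bromo-3,5,7,4'-tetra-O-benzyl-4-oxoepiafzelechin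
Product: 23 6-bromo-4β-[2-allyloxy-4,6-bis(benzyloxy)phenyl]-4α-hydroxy-3,5,7,4'-tetra-O-benzylepiafzelechin, via aryllithium 22 (not isolated)
Conditions: 21, t-BuLi (2 equiv), THF, −78 °C; then 18 premixed with anhydrous CeCl3 in THF, −78 °C; then H2O
Reagents that add atoms: none
Why: bromine–lithium exchange followed by cerium-promoted 1,2-addition to the ketone, which suppresses enolisation; the aryl group should enter from the β face, anti to the cis 2-aryl and 3-benzyloxy groups, and this centre is reset in step 16.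

Step 16
Reactants: 23 6-bromo-4β-[2-allyloxy-4,6-bis(benzyloxy)phenyl]-4α-hydroxy-3,5,7,4'-tetra-O-benzylepiafzelechin
Product: 24 6-bromo-4α-[2-allyloxy-4,6-bis(benzyloxy)phenyl]-3,5,7,4'-tetra-O-benzylepiafzelechin (2,3-cis-3,4-cis)
Conditions: n-Bu3SnH, CF3CO2H, CH2Cl2, 0 °C
Reagents that add atoms: none
Why: ionic hydrogenation, in which the doubly benzylic tertiary alcohol ionises and the tin hydride (a strong enough hydride donor for this highly stabilised cation) attacks the β face opposite the 2-aryl and 3-benzyloxy groups, placing the new aryl group α (C4 of unit 1).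

Step 17
Reactants: 24 6-bromo-4α-[2-allyloxy-4,6-bis(benzyloxy)phenyl]-3,5,7,4'-tetra-O-benzylepiafzelechin; 5 3,5,7,3',4'-penta-O-benzyl-4-oxoepicatechin
Product: 26 4α-hydroxy-3,5,7,3',4'-penta-O-benzylepicatechin-(4β→6)-[4α-(2-allyloxy-4,6-bis(benzyloxy)phenyl)-3,5,7,4'-tetra-O-benzylepiafzelechin], via C6 aryllithium 25 (not isolated)
Conditions: 24, t-BuLi (2 equiv), THF, −78 °C; then 5 premixed with anhydrous CeCl3 in THF, −78 °C; then H2O
Reagents that add atoms: none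
Why: bromine–lithium exchange at C6 of unit 1 and cerium-promoted 1,2-addition to the unit 2 ketone from its β face, the type of aryllithium addition known for protected 4-oxoflavan-3-ols; the carbinol centre is reset in step 18.

Step 18
Reactants: 26 4α-hydroxy-3,5,7,3',4'-penta-O-benzylepicatechin-(4β→6)-[4α-(2-allyloxy-4,6-bis(benzyloxy)phenyl)-3,5,7,4'-tetra-O-benzylepiafzelechin]
Product: 27 3,5,7,3',4'-penta-O-benzylepicatechin-(4α→6)-[4α-(2-allyloxy-4,6-bis(benzyloxy)phenyl)-3,5,7,4'-tetra-O-benzylepiafzelechin]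
Conditions: n-Bu3SnH, CF3CO2H, CH2Cl2, 0 °C
Reagents that add atoms: none
Why: ionic hydrogenation as in step 16, with hydride delivery to the β face of unit 2 setting its C4 as 4α (all-cis).

Step 19
Reactants: 27 3,5,7,3',4'-penta-O-benzylepicatechin-(4α→6)-[4α-(2-allyloxy-4,6-bis(benzyloxy)phenyl)-3,5,7,4'-tetra-O-benzylepiafzelechin]
Product: 28 3,5,7,3',4'-penta-O-benzylepicatechin-(4α→6)-[4α-(2-hydroxy-4,6-bis(benzyloxy)phenyl)-3,5,7,4'-tetra-O-benzylepiafzelechin] (trimer phenol)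
Conditions: Pd(PPh3)4 (5 mol %), morpholine, THF, rt
Reagents that add atoms: none
Why: Tsuji–Trost deallylation, in which zerovalent palladium ionises the allyl aryl ether and morpholine captures the π-allyl fragment while benzyl ethers stay inert.

Step 20
Reactants: 29 3,4-bis(benzyloxy)benzaldehyde
Product: 30 methyl (Z)-3-[3,4-bis(benzyloxy)phenyl]prop-2-enoate
Conditions: (CF3CH2O)2P(O)CH2CO2Me, KN(SiMe3)2, 18-crown-6, THF, −78 °C
Reagents that add atoms: methyl bis(2,2,2-trifluoroethyl)phosphonoacetate, COC(=O)CP(=O)(OCC(F)(F)F)OCC(F)(F)F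
Why: Still–Gennari olefination, whose electron-poor phosphonate gives the (Z)-cinnamate from an aromatic aldehyde under kinetic control.

Step 21
Reactants: 30 methyl (Z)-3-[3,4-bis(benzyloxy)phenyl]prop-2-enoate
Product: 31 methyl (2S,3S)-3-[3,4-bis(benzyloxy)phenyl]oxirane-2-carboxylate (cis-glycidate)
Conditions: (S,S)-[N,N'-bis(3,5-di-tert-butylsalicylidene)-1,2-cyclohexanediaminato]MnCl (5 mol %), 4-phenylpyridine N-oxide, NaOCl (aq, pH 11.3), CH2Cl2, 0 °C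
Reagents that add atoms: sodium hypochlorite, [Na+].[O-]Cl
Why: Jacobsen epoxidation of a cis-cinnamate ester, in which the (S,S) manganese salen complex selects the alkene face that gives the (2S,3S) cis-epoxide; the basic medium and the ester group protect the electron-rich aryl epoxide from ring opening.

Step 22
Reactants: 28 trimer phenol; 31 methyl (2S,3S)-3-[3,4-bis(benzyloxy)phenyl]oxirane-2-carboxylate
Product: 32 methyl (2S,3R)-3-[3,4-bis(benzyloxy)phenyl]-2-hydroxy-3-(aryloxy)propanoate in which aryl is the phenol ring of 28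
Conditions: 31 (2 equiv), Cs2CO3 (0.3 equiv), DMF, 60 °C
Reagents that add atoms: none
Why: SN2 opening of the aryl glycidate by the phenoxide at the benzylic carbon with inversion, which turns the cis-epoxide into the threo aryl ether whose two centres become C2 and C3 of unit 3 in the 2R,3R (2,3-cis) arrangement; the ester rules out Payne rearrangement.

Step 23
Reactants: 32 methyl (2S,3R)-3-[3,4-bis(benzyloxy)phenyl]-2-hydroxy-3-(aryloxy)propanoate
Product: 33 2-O-triethylsilyl ether of 32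
Conditions: Et3SiOTf, 2,6-lutidine, CH2Cl2, −78 to 0 °C
Reagents that add atoms: triethylsilyl trifluoromethanesulfonate, CC[Si](CC)(CC)OS(=O)(=O)C(F)(F)F
Why: silylation of the hindered secondary alcohol with a silyl triflate gives an ether that tolerates hydride and aryllithium reagents and is removed by fluoride.

Step 24
Reactants: 33 2-O-triethylsilyl ether of 32
Product: 34 (2S,3R)-3-[3,4-bis(benzyloxy)phenyl]-3-(aryloxy)-2-(triethylsilyloxy)propanal (aryl as in 32)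
Conditions: i-Bu2AlH, CH2Cl2, −78 °C; then MeOH and potassium sodium tartrate (aq)
Reagents that add atoms: none
Why: partial reduction of an α-silyloxy ester, whose tetrahedral aluminium hemiacetal is stable at −78 °C and releases the aldehyde only on work-up, so the α-centre is not exposed to base.

Step 25
Reactants: 9 6-bromo-3,5,7,3',4'-penta-O-benzylepicatechin; 34 (2S,3R)-3-[3,4-bis(benzyloxy)phenyl]-3-(aryloxy)-2-(triethylsilyloxy)propanal
Product: 36 seco-tetramer 3-O-triethylsilyl 4-ol (unit 3 numbering; ring C open between C4 and C4a; C4 epimers), via penta-O-benzylepicatechin-6-yllithium 35 (not isolated)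
Conditions: 9 (1.5 equiv), t-BuLi (2 equiv per 9), THF, −78 °C; then 34, −78 °C; then H2O
Reagents that add atoms: none
Why: bromine–lithium exchange and 1,2-addition of the aryllithium to the aldehyde forms the C4(unit 3)–C6(unit 4) bond; the configuration at C4 and any 1,2-silyl shift between O3 and O4 are immaterial because both oxygens are acetylated next and C4 is ionised in step 27.

Step 26
Reactants: 36 seco-tetramer 3-O-triethylsilyl 4-ol
Product: 38 seco-tetramer 3,4-diacetate (ring C of unit 3 open between C4 and C4a; C4 epimers), via seco-tetramer 3,4-diol 37 (not isolated)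
Conditions: n-Bu4NF, THF, 0 °C; then Ac2O, pyridine, DMAP, rt
Reagents that add atoms: acetic anhydride, CC(=O)OC(C)=O
Why: fluoride desilylation followed by DMAP-catalysed acetylation installs the benzylic leaving group on O4 and the participating ester on O3 in one flask.

Step 27
Reactants: 38 seco-tetramer 3,4-diacetate
Product: 39 octadeca-O-benzyl tetramer with unit 3 as its 3-O-acetate
Conditions: BF3·OEt2 (0.5 equiv), CH2Cl2, −78 to −20 °C
Reagents that add atoms: none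
Why: BF3·OEt2 ionises the C4 acetate of either epimer because the cation is benzylic to the trioxygenated ring A of unit 4, and the carbonyl oxygen of the neighbouring 3-acetate closes onto it to give a 1,3-dioxolan-2-ylium (acetoxonium) ion whose trans isomer is favoured and which equilibrates through the open cation, so both epimers of 38 funnel into one intermediate. C4a of the aryl ether then attacks C4 from the side opposite the bridging oxygen, an intramolecular Friedel–Crafts alkylation of the kind that converts 3-aryloxy-1-arylpropyl cations into 4-arylchromans, combined with the anchimeric assistance of a vicinal ester that is known to give 1,2-trans products. Ring C of unit 3 closes as a six-membered ring, endo with respect to the C4a=C8a bond of the arene and exo with respect to the breaking C4–O bond of the dioxolanylium ion. The new stereocentre C4 is controlled by the C3 acetate: rear-side opening of the trans-acetoxonium ion places unit 4 trans to O3 (4β). The step needs regioselectivity for C4a and ionisation at C4 only; the first is secured because C8, the other ortho carbon of O1, carries unit 1 and C6 cannot reach C4, the second because the C4 acetate is the only benzylic ester, while the B ring on C2 is far less nucleophilic than ring A and could only close a five-membered ring.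

Step 28
Reactants: 39 octadeca-O-benzyl tetramer 3-O-acetate
Product: 40 octadeca-O-benzyl tetramer (free 3-OH on unit 3)
Conditions: K2CO3 (cat.), MeOH/THF, rt
Reagents that add atoms: none
Why: base-catalysed transesterification (Zemplén-type methanolysis) removes the single acetate without touching benzyl ethers or stereocentres.

Step 29
Reactants: 40 octadeca-O-benzyl tetramer
Product: 41 CNP0103636.2
Conditions: H2 (1 atm), Pd(OH)2/C, THF/MeOH/H2O, rt
Reagents that add atoms: none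
Why: catalytic hydrogenolysis cleaves the eighteen benzyl ethers under neutral conditions, which should leave the interflavan bonds and all eleven stereocentres intact.

**Compound list**

1 | (−)-epicatechin | O[C@@H]1Cc2c(O)cc(O)cc2O[C@@H]1c1ccc(O)c(O)c1 | starting material
2 | 5,7,3',4'-tetra-O-benzyl-(−)-epicatechin | O[C@@H]1Cc2c(OCc9ccccc9)cc(OCc9ccccc9)cc2O[C@@H]1c1ccc(OCc9ccccc9)c(OCc9ccccc9)c1 | intermediate (not isolated)
3 | 3,5,7,3',4'-penta-O-benzyl-(−)-epicatechin | c9ccccc9CO[C@@H]1Cc2c(OCc9ccccc9)cc(OCc9ccccc9)cc2O[C@@H]1c1ccc(OCc9ccccc9)c(OCc9ccccc9)c1 | intermediate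
4 | 3,5,7,3',4'-penta-O-benzyl-4β-hydroxyepicatechin | O[C@H]1c2c(OCc9ccccc9)cc(OCc9ccccc9)cc2O[C@H](c2ccc(OCc9ccccc9)c(OCc9ccccc9)c2)[C@@H]1OCc9ccccc9 | intermediate
5 | 3,5,7,3',4'-penta-O-benzyl-4-oxoepicatechin (2,3-cis) | O=C1c2c(OCc9ccccc9)cc(OCc9ccccc9)cc2O[C@H](c2ccc(OCc9ccccc9)c(OCc9ccccc9)c2)[C@@H]1OCc9ccccc9 | intermediate
6 | 8-iodo-3,5,7,3',4'-penta-O-benzylepicatechin | c9ccccc9CO[C@@H]1Cc2c(OCc9ccccc9)cc(OCc9ccccc9)c(I)c2O[C@@H]1c1ccc(OCc9ccccc9)c(OCc9ccccc9)c1 | intermediate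
7 | 6-bromo-8-iodo-3,5,7,3',4'-penta-O-benzylepicatechin | c9ccccc9CO[C@@H]1Cc2c(OCc9ccccc9)c(Br)c(OCc9ccccc9)c(I)c2O[C@@H]1c1ccc(OCc9ccccc9)c(OCc9ccccc9)c1 | intermediate
8 | 6-bromo-3,5,7,3',4'-penta-O-benzylepicatechin-8-ylmagnesium chloride | c9ccccc9CO[C@@H]1Cc2c(OCc9ccccc9)c(Br)c(OCc9ccccc9)c([Mg]Cl)c2O[C@@H]1c1ccc(OCc9ccccc9)c(OCc9ccccc9)c1 | intermediate (not isolated)
9 | 6-bromo-3,5,7,3',4'-penta-O-benzylepicatechin | c9ccccc9CO[C@@H]1Cc2c(OCc9ccccc9)c(Br)c(OCc9ccccc9)cc2O[C@@H]1c1ccc(OCc9ccccc9)c(OCc9ccccc9)c1 | intermediate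
10 | (−)-epiafzelechin | O[C@@H]1Cc2c(O)cc(O)cc2O[C@@H]1c1ccc(O)cc1 | starting material
11 | 5,7,4'-tri-O-benzyl-(−)-epiafzelechin | O[C@@H]1Cc2c(OCc9ccccc9)cc(OCc9ccccc9)cc2O[C@@H]1c1ccc(OCc9ccccc9)cc1 | intermediate (not isolated)
12 | 3,5,7,4'-tetra-O-benzyl-(−)-epiafzelechin | c9ccccc9CO[C@@H]1Cc2c(OCc9ccccc9)cc(OCc9ccccc9)cc2O[C@@H]1c1ccc(OCc9ccccc9)cc1 | intermediate
13 | 8-iodo-3,5,7,4'-tetra-O-benzylepiafzelechin | c9ccccc9CO[C@@H]1Cc2c(OCc9ccccc9)cc(OCc9ccccc9)c(I)c2O[C@@H]1c1ccc(OCc9ccccc9)cc1 | intermediate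
14 | 6-bromo-8-iodo-3,5,7,4'-tetra-O-benzylepiafzelechin | c9ccccc9CO[C@@H]1Cc2c(OCc9ccccc9)c(Br)c(OCc9ccccc9)c(I)c2O[C@@H]1c1ccc(OCc9ccccc9)cc1 | intermediate
15 | 6-bromo-3,5,7,4'-tetra-O-benzylepiafzelechin-8-ylmagnesium chloride | c9ccccc9CO[C@@H]1Cc2c(OCc9ccccc9)c(Br)c(OCc9ccccc9)c([Mg]Cl)c2O[C@@H]1c1ccc(OCc9ccccc9)cc1 | intermediate (not isolated)
16 | 6-bromo-3,5,7,4'-tetra-O-benzylepiafzelechin | c9ccccc9CO[C@@H]1Cc2c(OCc9ccccc9)c(Br)c(OCc9ccccc9)cc2O[C@@H]1c1ccc(OCc9ccccc9)cc1 | intermediate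
17 | 6-bromo-3,5,7,4'-tetra-O-benzyl-4β-hydroxyepiafzelechin | O[C@H]1c2c(OCc9ccccc9)c(Br)c(OCc9ccccc9)cc2O[C@H](c2ccc(OCc9ccccc9)cc2)[C@@H]1OCc9ccccc9 | intermediate
18 | 6-bromo-3,5,7,4'-tetra-O-benzyl-4-oxoepiafzelechin (2,3-cis) | O=C1c2c(OCc9ccccc9)c(Br)c(OCc9ccccc9)cc2O[C@H](c2ccc(OCc9ccccc9)cc2)[C@@H]1OCc9ccccc9 | intermediate
19 | 3,5-bis(benzyloxy)phenol | Oc1cc(OCc9ccccc9)cc(OCc9ccccc9)c1 | starting material
20 | 2-bromo-3,5-bis(benzyloxy)phenol | Oc1cc(OCc9ccccc9)cc(OCc9ccccc9)c1Br | intermediate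
21 | 1-allyloxy-2-bromo-3,5-bis(benzyloxy)benzene | C=CCOc1cc(OCc9ccccc9)cc(OCc9ccccc9)c1Br | intermediate
22 | 2-allyloxy-4,6-bis(benzyloxy)phenyllithium | C=CCOc1cc(OCc9ccccc9)cc(OCc9ccccc9)c1[Li] | intermediate (not isolated)
23 | 6-bromo-4β-[2-allyloxy-4,6-bis(benzyloxy)phenyl]-4α-hydroxy-3,5,7,4'-tetra-O-benzylepiafzelechin | c9ccccc9COc1ccc([C@H]2Oc3cc(OCc9ccccc9)c(Br)c(OCc9ccccc9)c3[C@](O)(c3c(OCc9ccccc9)cc(OCc9ccccc9)cc3OCC=C)[C@H]2OCc9ccccc9)cc1 | intermediate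
24 | 6-bromo-4α-[2-allyloxy-4,6-bis(benzyloxy)phenyl]-3,5,7,4'-tetra-O-benzylepiafzelechin (all-cis) | c9ccccc9COc1ccc([C@H]2Oc3cc(OCc9ccccc9)c(Br)c(OCc9ccccc9)c3[C@@H](c3c(OCc9ccccc9)cc(OCc9ccccc9)cc3OCC=C)[C@H]2OCc9ccccc9)cc1 | intermediate
25 | 6-lithio analogue of 24 | c9ccccc9COc1ccc([C@H]2Oc3cc(OCc9ccccc9)c([Li])c(OCc9ccccc9)c3[C@@H](c3c(OCc9ccccc9)cc(OCc9ccccc9)cc3OCC=C)[C@H]2OCc9ccccc9)cc1 | intermediate (not isolated)
26 | 4α-hydroxy-3,5,7,3',4'-penta-O-benzylepicatechin-(4β→6)-[4α-(2-allyloxy-4,6-bis(benzyloxy)phenyl)-3,5,7,4'-tetra-O-benzylepiafzelechin] | c9ccccc9COc1ccc([C@H]2Oc3cc(OCc9ccccc9)c([C@@]4(O)c5c(OCc9ccccc9)cc(OCc9ccccc9)cc5O[C@H](c5ccc(OCc9ccccc9)c(OCc9ccccc9)c5)[C@@H]4OCc9ccccc9)c(OCc9ccccc9)c3[C@@H](c3c(OCc9ccccc9)cc(OCc9ccccc9)cc3OCC=C)[C@H]2OCc9ccccc9)cc1 | intermediate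
27 | 3,5,7,3',4'-penta-O-benzylepicatechin-(4α→6)-[4α-(2-allyloxy-4,6-bis(benzyloxy)phenyl)-3,5,7,4'-tetra-O-benzylepiafzelechin] | c9ccccc9COc1ccc([C@H]2Oc3cc(OCc9ccccc9)c([C@@H]4c5c(OCc9ccccc9)cc(OCc9ccccc9)cc5O[C@H](c5ccc(OCc9ccccc9)c(OCc9ccccc9)c5)[C@@H]4OCc9ccccc9)c(OCc9ccccc9)c3[C@@H](c3c(OCc9ccccc9)cc(OCc9ccccc9)cc3OCC=C)[C@H]2OCc9ccccc9)cc1 | intermediate
28 | 3,5,7,3',4'-penta-O-benzylepicatechin-(4α→6)-[4α-(2-hydroxy-4,6-bis(benzyloxy)phenyl)-3,5,7,4'-tetra-O-benzylepiafzelechin] (trimer phenol) | c9ccccc9COc1ccc([C@H]2Oc3cc(OCc9ccccc9)c([C@@H]4c5c(OCc9ccccc9)cc(OCc9ccccc9)cc5O[C@H](c5ccc(OCc9ccccc9)c(OCc9ccccc9)c5)[C@@H]4OCc9ccccc9)c(OCc9ccccc9)c3[C@@H](c3c(OCc9ccccc9)cc(OCc9ccccc9)cc3O)[C@H]2OCc9ccccc9)cc1 | intermediate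
29 | 3,4-bis(benzyloxy)benzaldehyde | O=Cc1ccc(OCc9ccccc9)c(OCc9ccccc9)c1 | starting material
30 | methyl (Z)-3-[3,4-bis(benzyloxy)phenyl]prop-2-enoate | COC(=O)/C=C\c1ccc(OCc9ccccc9)c(OCc9ccccc9)c1 | intermediate
31 | methyl (2S,3S)-3-[3,4-bis(benzyloxy)phenyl]oxirane-2-carboxylate (cis) | COC(=O)[C@H]1O[C@H]1c1ccc(OCc9ccccc9)c(OCc9ccccc9)c1 | intermediate
32 | methyl (2S,3R)-3-[3,4-bis(benzyloxy)phenyl]-2-hydroxy-3-(aryloxy)propanoate, aryl = phenol ring of 28 | c9ccccc9COc1ccc([C@H]2Oc3cc(OCc9ccccc9)c([C@@H]4c5c(OCc9ccccc9)cc(OCc9ccccc9)cc5O[C@H](c5ccc(OCc9ccccc9)c(OCc9ccccc9)c5)[C@@H]4OCc9ccccc9)c(OCc9ccccc9)c3[C@@H](c3c(OCc9ccccc9)cc(OCc9ccccc9)cc3O[C@H](c3ccc(OCc9ccccc9)c(OCc9ccccc9)c3)[C@H](O)C(=O)OC)[C@H]2OCc9ccccc9)cc1 | intermediate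
33 | 2-O-triethylsilyl ether of 32 | c9ccccc9COc1ccc([C@H]2Oc3cc(OCc9ccccc9)c([C@@H]4c5c(OCc9ccccc9)cc(OCc9ccccc9)cc5O[C@H](c5ccc(OCc9ccccc9)c(OCc9ccccc9)c5)[C@@H]4OCc9ccccc9)c(OCc9ccccc9)c3[C@@H](c3c(OCc9ccccc9)cc(OCc9ccccc9)cc3O[C@H](c3ccc(OCc9ccccc9)c(OCc9ccccc9)c3)[C@H](O[Si](CC)(CC)CC)C(=O)OC)[C@H]2OCc9ccccc9)cc1 | intermediate
34 | (2S,3R)-3-[3,4-bis(benzyloxy)phenyl]-3-(aryloxy)-2-(triethylsilyloxy)propanal, aryl as in 32 | c9ccccc9COc1ccc([C@H]2Oc3cc(OCc9ccccc9)c([C@@H]4c5c(OCc9ccccc9)cc(OCc9ccccc9)cc5O[C@H](c5ccc(OCc9ccccc9)c(OCc9ccccc9)c5)[C@@H]4OCc9ccccc9)c(OCc9ccccc9)c3[C@@H](c3c(OCc9ccccc9)cc(OCc9ccccc9)cc3O[C@H](c3ccc(OCc9ccccc9)c(OCc9ccccc9)c3)[C@H](O[Si](CC)(CC)CC)C=O)[C@H]2OCc9ccccc9)cc1 | intermediate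
35 | 3,5,7,3',4'-penta-O-benzylepicatechin-6-yllithium | c9ccccc9CO[C@@H]1Cc2c(OCc9ccccc9)c([Li])c(OCc9ccccc9)cc2O[C@@H]1c1ccc(OCc9ccccc9)c(OCc9ccccc9)c1 | intermediate (not isolated)
36 | seco-tetramer 3-O-triethylsilyl 4-ol (C4 epimers) | c9ccccc9COc1ccc([C@H]2Oc3cc(OCc9ccccc9)c([C@@H]4c5c(OCc9ccccc9)cc(OCc9ccccc9)cc5O[C@H](c5ccc(OCc9ccccc9)c(OCc9ccccc9)c5)[C@@H]4OCc9ccccc9)c(OCc9ccccc9)c3[C@@H](c3c(OCc9ccccc9)cc(OCc9ccccc9)cc3O[C@H](c3ccc(OCc9ccccc9)c(OCc9ccccc9)c3)[C@H](O[Si](CC)(CC)CC)C(O)c3c(OCc9ccccc9)cc4c(c3OCc9ccccc9)C[C@@H](OCc9ccccc9)[C@@H](c3ccc(OCc9ccccc9)c(OCc9ccccc9)c3)O4)[C@H]2OCc9ccccc9)cc1 | intermediate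
37 | seco-tetramer 3,4-diol (C4 epimers) | c9ccccc9COc1ccc([C@H]2Oc3cc(OCc9ccccc9)c([C@@H]4c5c(OCc9ccccc9)cc(OCc9ccccc9)cc5O[C@H](c5ccc(OCc9ccccc9)c(OCc9ccccc9)c5)[C@@H]4OCc9ccccc9)c(OCc9ccccc9)c3[C@@H](c3c(OCc9ccccc9)cc(OCc9ccccc9)cc3O[C@H](c3ccc(OCc9ccccc9)c(OCc9ccccc9)c3)[C@H](O)C(O)c3c(OCc9ccccc9)cc4c(c3OCc9ccccc9)C[C@@H](OCc9ccccc9)[C@@H](c3ccc(OCc9ccccc9)c(OCc9ccccc9)c3)O4)[C@H]2OCc9ccccc9)cc1 | intermediate (not isolated)
38 | seco-tetramer 3,4-diacetate, ring C of unit 3 open between C4 and C4a (C4 epimers) | c9ccccc9COc1ccc([C@H]2Oc3cc(OCc9ccccc9)c([C@@H]4c5c(OCc9ccccc9)cc(OCc9ccccc9)cc5O[C@H](c5ccc(OCc9ccccc9)c(OCc9ccccc9)c5)[C@@H]4OCc9ccccc9)c(OCc9ccccc9)c3[C@@H](c3c(OCc9ccccc9)cc(OCc9ccccc9)cc3O[C@H](c3ccc(OCc9ccccc9)c(OCc9ccccc9)c3)[C@H](OC(C)=O)C(OC(C)=O)c3c(OCc9ccccc9)cc4c(c3OCc9ccccc9)C[C@@H](OCc9ccccc9)[C@@H](c3ccc(OCc9ccccc9)c(OCc9ccccc9)c3)O4)[C@H]2OCc9ccccc9)cc1 | intermediate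
39 | octadeca-O-benzyl tetramer, unit 3 as 3-O-acetate | c9ccccc9COc1ccc([C@H]2Oc3cc(OCc9ccccc9)c([C@@H]4c5c(OCc9ccccc9)cc(OCc9ccccc9)cc5O[C@H](c5ccc(OCc9ccccc9)c(OCc9ccccc9)c5)[C@@H]4OCc9ccccc9)c(OCc9ccccc9)c3[C@@H](c3c(OCc9ccccc9)cc(OCc9ccccc9)c4c3O[C@H](c3ccc(OCc9ccccc9)c(OCc9ccccc9)c3)[C@H](OC(C)=O)[C@H]4c3c(OCc9ccccc9)cc4c(c3OCc9ccccc9)C[C@@H](OCc9ccccc9)[C@@H](c3ccc(OCc9ccccc9)c(OCc9ccccc9)c3)O4)[C@H]2OCc9ccccc9)cc1 | intermediate
40 | octadeca-O-benzyl tetramer with free 3-OH on unit 3 | c9ccccc9COc1ccc([C@H]2Oc3cc(OCc9ccccc9)c([C@@H]4c5c(OCc9ccccc9)cc(OCc9ccccc9)cc5O[C@H](c5ccc(OCc9ccccc9)c(OCc9ccccc9)c5)[C@@H]4OCc9ccccc9)c(OCc9ccccc9)c3[C@@H](c3c(OCc9ccccc9)cc(OCc9ccccc9)c4c3O[C@H](c3ccc(OCc9ccccc9)c(OCc9ccccc9)c3)[C@H](O)[C@H]4c3c(OCc9ccccc9)cc4c(c3OCc9ccccc9)C[C@@H](OCc9ccccc9)[C@@H](c3ccc(OCc9ccccc9)c(OCc9ccccc9)c3)O4)[C@H]2OCc9ccccc9)cc1 | intermediate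
41 | CNP0103636.2 | Oc1ccc([C@H]2Oc3cc(O)c([C@@H]4c5c(O)cc(O)cc5O[C@H](c5ccc(O)c(O)c5)[C@@H]4O)c(O)c3[C@@H](c3c(O)cc(O)c4c3O[C@H](c3ccc(O)c(O)c3)[C@H](O)[C@H]4c3c(O)cc4c(c3O)C[C@@H](O)[C@@H](c3ccc(O)c(O)c3)O4)[C@H]2O)cc1 | target

**Step count and risks**

Total step count: 29. Longest linear sequence: 19 steps (from 10 through steps 7–12, 15–19 and 22–29 to 41).

Steps most likely to fail:

Step 27. The Lewis acid may ionise the benzylic aryl ether at C2 in competition with C4, or the open cation may close without acetate control, so that facial selectivity at C4 is lost. The fallback sets out from aldehyde 34 and from 3 and comes back to the route at 41; it closes ring C of unit 3 before unit 4 arrives. NBS would brominate 3 at C8 to give 8-bromo-3,5,7,3',4'-penta-O-benzylepicatechin F1, which leaves C6 as its only nucleophilic ring A carbon. BF3·OEt2 at −78 °C would cyclise 34 by intramolecular Friedel–Crafts hydroxyalkylation at C4a to the trimeric flavan-4-ol 3-O-triethylsilyl ether F2. With F1 added and the mixture warmed, the flavan-4-yl cation of unit 3 would be captured by C6 of F1 on the face away from the cis 2-aryl and 3-silyloxy groups (the classical 3,4-trans interflavan coupling) to give the 8-bromo tetramer 3-O-triethylsilyl ether F3. n-Bu4NF would give the 8-bromo tetramer 3-ol F4, and hydrogenolysis over Pd(OH)2/C with Et3N would remove the benzyl ethers and the bromine to give 41.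

Step 22. The hindered phenoxide may react slowly, so that attack at C2 of the glycidate or SN1-type leakage at the electron-rich benzylic carbon erodes regio- and stereoselectivity. The fallback sets out from 31 and 28 and comes back at aldehyde 34. NaBH4 would reduce the ester of 31 to the epoxy alcohol [(2R,3S)-3-(3,4-bis(benzyloxy)phenyl)oxiran-2-yl]methanol F5. Ti(OiPr)4 would bind this epoxy alcohol and deliver phenol 28 to C3 with inversion (the titanium-mediated C3-selective opening of 2,3-epoxy alcohols) to give the aryloxy 1,2-diol F6. Et3SiCl and imidazole would give the bis(triethylsilyl) ether F7, and Swern oxidation, which converts a primary triethylsilyl ether directly into the aldehyde and leaves the secondary one, would return 34.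

Step 17. The hindered, basic aryl nucleophile 25 may deprotonate ketone 5 (enolisation with C3 epimerisation or β-elimination) instead of adding to it. The fallback sets out from bromide 16 and ketone 5 and comes back at 27; it reverses the order of the two ketone additions so that the much less hindered C6-lithiated flavan is the nucleophile. Bromide 16 (t-BuLi, then 5 with CeCl3) would give the dimeric tertiary alcohol F8, and n-Bu3SnH/CF3CO2H the all-cis dimer penta-O-benzylepicatechin-(4α→6)-tetra-O-benzylepiafzelechin F9. DDQ/H2O would oxidise the free C4 methylene of the epiafzelechin unit (the C4–H of unit 2 is a shielded tertiary centre) to the 4β-ol F10, and Dess–Martin oxidation would give the dimer ketone F11. Aryllithium 22 with CeCl3 would add to give the tertiary alcohol F12, which n-Bu3SnH/CF3CO2H would reduce to 27.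

**Further compounds**

F1 | step 27 | 8-bromo-3,5,7,3',4'-penta-O-benzylepicatechin | c9ccccc9CO[C@@H]1Cc2c(OCc9ccccc9)cc(OCc9ccccc9)c(Br)c2O[C@@H]1c1ccc(OCc9ccccc9)c(OCc9ccccc9)c1
F2 | step 27 | trimeric flavan-4-ol 3-O-triethylsilyl ether (ring C of unit 3 closed, C4 epimers) | c9ccccc9COc1ccc([C@H]2Oc3cc(OCc9ccccc9)c([C@@H]4c5c(OCc9ccccc9)cc(OCc9ccccc9)cc5O[C@H](c5ccc(OCc9ccccc9)c(OCc9ccccc9)c5)[C@@H]4OCc9ccccc9)c(OCc9ccccc9)c3[C@@H](c3c(OCc9ccccc9)cc(OCc9ccccc9)c4c3O[C@H](c3ccc(OCc9ccccc9)c(OCc9ccccc9)c3)[C@H](O[Si](CC)(CC)CC)C4O)[C@H]2OCc9ccccc9)cc1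
F3 | step 27 | 8-bromo (unit 4) octadeca-O-benzyl tetramer 3-O-triethylsilyl ether (unit 3) | c9ccccc9COc1ccc([C@H]2Oc3cc(OCc9ccccc9)c([C@@H]4c5c(OCc9ccccc9)cc(OCc9ccccc9)cc5O[C@H](c5ccc(OCc9ccccc9)c(OCc9ccccc9)c5)[C@@H]4OCc9ccccc9)c(OCc9ccccc9)c3[C@@H](c3c(OCc9ccccc9)cc(OCc9ccccc9)c4c3O[C@H](c3ccc(OCc9ccccc9)c(OCc9ccccc9)c3)[C@H](O[Si](CC)(CC)CC)[C@H]4c3c(OCc9ccccc9)c(Br)c4c(c3OCc9ccccc9)C[C@@H](OCc9ccccc9)[C@@H](c3ccc(OCc9ccccc9)c(OCc9ccccc9)c3)O4)[C@H]2OCc9ccccc9)cc1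
F4 | step 27 | 8-bromo (unit 4) octadeca-O-benzyl tetramer with free 3-OH on unit 3 | c9ccccc9COc1ccc([C@H]2Oc3cc(OCc9ccccc9)c([C@@H]4c5c(OCc9ccccc9)cc(OCc9ccccc9)cc5O[C@H](c5ccc(OCc9ccccc9)c(OCc9ccccc9)c5)[C@@H]4OCc9ccccc9)c(OCc9ccccc9)c3[C@@H](c3c(OCc9ccccc9)cc(OCc9ccccc9)c4c3O[C@H](c3ccc(OCc9ccccc9)c(OCc9ccccc9)c3)[C@H](O)[C@H]4c3c(OCc9ccccc9)c(Br)c4c(c3OCc9ccccc9)C[C@@H](OCc9ccccc9)[C@@H](c3ccc(OCc9ccccc9)c(OCc9ccccc9)c3)O4)[C@H]2OCc9ccccc9)cc1
F5 | step 22 | [(2R,3S)-3-(3,4-bis(benzyloxy)phenyl)oxiran-2-yl]methanol (cis) | OC[C@H]1O[C@H]1c1ccc(OCc9ccccc9)c(OCc9ccccc9)c1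
F6 | step 22 | (2R,3R)-3-[3,4-bis(benzyloxy)phenyl]-3-(aryloxy)propane-1,2-diol, aryl = phenol ring of 28 | c9ccccc9COc1ccc([C@H]2Oc3cc(OCc9ccccc9)c([C@@H]4c5c(OCc9ccccc9)cc(OCc9ccccc9)cc5O[C@H](c5ccc(OCc9ccccc9)c(OCc9ccccc9)c5)[C@@H]4OCc9ccccc9)c(OCc9ccccc9)c3[C@@H](c3c(OCc9ccccc9)cc(OCc9ccccc9)cc3O[C@H](c3ccc(OCc9ccccc9)c(OCc9ccccc9)c3)[C@H](O)CO)[C@H]2OCc9ccccc9)cc1
F7 | step 22 | 1,2-bis(triethylsilyl) ether of F6 | c9ccccc9COc1ccc([C@H]2Oc3cc(OCc9ccccc9)c([C@@H]4c5c(OCc9ccccc9)cc(OCc9ccccc9)cc5O[C@H](c5ccc(OCc9ccccc9)c(OCc9ccccc9)c5)[C@@H]4OCc9ccccc9)c(OCc9ccccc9)c3[C@@H](c3c(OCc9ccccc9)cc(OCc9ccccc9)cc3O[C@H](c3ccc(OCc9ccccc9)c(OCc9ccccc9)c3)[C@H](O[Si](CC)(CC)CC)CO[Si](CC)(CC)CC)[C@H]2OCc9ccccc9)cc1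
F8 | step 17 | 4α-hydroxy-3,5,7,3',4'-penta-O-benzylepicatechin-(4β→6)-3,5,7,4'-tetra-O-benzylepiafzelechin (tertiary alcohol) | c9ccccc9COc1ccc([C@H]2Oc3cc(OCc9ccccc9)c([C@@]4(O)c5c(OCc9ccccc9)cc(OCc9ccccc9)cc5O[C@H](c5ccc(OCc9ccccc9)c(OCc9ccccc9)c5)[C@@H]4OCc9ccccc9)c(OCc9ccccc9)c3C[C@H]2OCc9ccccc9)cc1
F9 | step 17 | 3,5,7,3',4'-penta-O-benzylepicatechin-(4α→6)-3,5,7,4'-tetra-O-benzylepiafzelechin | c9ccccc9COc1ccc([C@H]2Oc3cc(OCc9ccccc9)c([C@@H]4c5c(OCc9ccccc9)cc(OCc9ccccc9)cc5O[C@H](c5ccc(OCc9ccccc9)c(OCc9ccccc9)c5)[C@@H]4OCc9ccccc9)c(OCc9ccccc9)c3C[C@H]2OCc9ccccc9)cc1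
F10 | step 17 | 4β-hydroxy derivative of F9 at C4 of the epiafzelechin unit | c9ccccc9COc1ccc([C@H]2Oc3cc(OCc9ccccc9)c([C@@H]4c5c(OCc9ccccc9)cc(OCc9ccccc9)cc5O[C@H](c5ccc(OCc9ccccc9)c(OCc9ccccc9)c5)[C@@H]4OCc9ccccc9)c(OCc9ccccc9)c3[C@H](O)[C@H]2OCc9ccccc9)cc1
F11 | step 17 | 4-oxo derivative of F9 at C4 of the epiafzelechin unit | c9ccccc9COc1ccc([C@H]2Oc3cc(OCc9ccccc9)c([C@@H]4c5c(OCc9ccccc9)cc(OCc9ccccc9)cc5O[C@H](c5ccc(OCc9ccccc9)c(OCc9ccccc9)c5)[C@@H]4OCc9ccccc9)c(OCc9ccccc9)c3C(=O)[C@H]2OCc9ccccc9)cc1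
F12 | step 17 | 3,5,7,3',4'-penta-O-benzylepicatechin-(4α→6)-[4β-(2-allyloxy-4,6-bis(benzyloxy)phenyl)-4α-hydroxy-3,5,7,4'-tetra-O-benzylepiafzelechin] | c9ccccc9COc1ccc([C@H]2Oc3cc(OCc9ccccc9)c([C@@H]4c5c(OCc9ccccc9)cc(OCc9ccccc9)cc5O[C@H](c5ccc(OCc9ccccc9)c(OCc9ccccc9)c5)[C@@H]4OCc9ccccc9)c(OCc9ccccc9)c3[C@](O)(c3c(OCc9ccccc9)cc(OCc9ccccc9)cc3OCC=C)[C@H]2OCc9ccccc9)cc1
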